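**Plan**

Locants: C1'–C16' number the acyl chain from the ester carbonyl. Ring locants are those of 5,6,7,7a-tetrahydro-1-benzofuran-2(4H)-one.

1. Cuts: first C6'–C7' (gives 1-bromodecane and the hex-5-enoate of the bicyclic alcohol). Then C3=C3a and O1–C2 of the butenolide (gives an α-ketol and a C2 cumulene ylide). Then C7a–O1 (gives an enol ether and peracid oxygen). Last the C6–O acyl bond (gives actinol and hex-5-enoyl chloride).
2. Forward: the carbocycle is bought as achiral ketoisophorone and reduced twice. The C1'–C6' half of the chain goes on early and is the only protecting group. C7a–OH and then the lactone ring follow, and the chain is completed in the last step.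
3. Enabling feature: C6' and C7' are unbranched CH2 groups, and four CH2 groups separate C6' from the ester carbonyl. The bicycle has no O–H and no acidic C–H beside the C3=C3a–C2=O unit, because C4 and C7a are quaternary. Its only alkene is shielded and trisubstituted, so a terminal vinyl group can be hydroborated and cross-coupled next to it.
4. Stereochemistry: an ene-reductase sets the methyl centre of levodione (R). That centre steers the ketone hydrogenation to the 4R carbinol (C6 of the target) and is then erased. The C6 acyloxy group sends the peracid to the opposite ring face and so sets C7a (R).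

Key step: step 7

Remark: the carbinol carbon is R in 3, 5 and 6 and S from 7 onwards. Oxygenation of the future C7a changes the CIP ranking of its two ring neighbours; the spatial arrangement does not change.

Step 1
Reactants: 1 ketoisophorone (2,6,6-trimethylcyclohex-2-ene-1,4-dione)
Product: 2 (6R)-levodione [(6R)-2,2,6-trimethylcyclohexane-1,4-dione]
Conditions: OYE2 ene-reductase (cat.), NADP+ (cat.), glucose dehydrogenase (cat.), D-glucose, phosphate buffer pH 7, 30 °C
Reagents that add atoms: none
Why: Asymmetric bioreduction of an activated alkene by an Old Yellow Enzyme: flavin hydride and an active-site proton add trans across C2=C3 inside the chiral pocket, which should set the methyl-bearing centre as R, while glucose and glucose dehydrogenase recycle NADPH.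

Step 2
Reactants: 2 (6R)-levodione
Product: 3 (4R,6R)-actinol [(4R,6R)-4-hydroxy-2,2,6-trimethylcyclohexan-1-one, OH trans to the 6-methyl group]
Conditions: H2, Raney Ni (cat.), MeOH, rt; crystallisation
Reagents that add atoms: none
Why: Chemoselective heterogeneous ketone hydrogenation of the unhindered C4 carbonyl (C1 lies between CMe2 and CHMe); as with 3,3,5-trimethylcyclohexanone the axial C2 methyl blocks the axial face, so hydrogen should arrive from the equatorial side and give the axial 4R alcohol trans to the 6-methyl group, and the minor cis isomer must be removed here because C6 is erased later.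

Step 3
Reactants: 3 (4R,6R)-actinol; 4 hex-5-enoyl chloride
Product: 5 (1R,5R)-3,3,5-trimethyl-4-oxocyclohexyl hex-5-enoate
Conditions: pyridine, DMAP (cat.), CH2Cl2, 0 °C to rt
Reagents that add atoms: none
Why: DMAP-catalysed acylation of the secondary alcohol with retention at the carbinol carbon; the ester brings in C1'–C6', masks the oxygen for the rest of the route and carries the terminal vinyl handle.

Step 4
Reactants: 5 (1R,5R)-3,3,5-trimethyl-4-oxocyclohexyl hex-5-enoate
Product: 6 (1R)-3,5,5-trimethyl-4-(trimethylsilyloxy)cyclohex-3-en-1-yl hex-5-enoate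
Conditions: TMSOTf, Et3N, CH2Cl2, 0 °C to rt
Reagents that add atoms: trimethylsilyl triflate, C[Si](C)(C)OS(=O)(=O)C(F)(F)F
Why: Soft enolisation (silyl triflate and tertiary amine): the ketone has only one enolisable position because the other α-carbon is quaternary, ketones are silylated much faster than alkyl esters under these conditions, and the methyl stereocentre is erased on purpose.

Step 5
Reactants: 6 (1R)-3,5,5-trimethyl-4-(trimethylsilyloxy)cyclohex-3-en-1-yl hex-5-enoate
Product: 8 (1S,3R)-3-hydroxy-3,5,5-trimethyl-4-oxocyclohexyl hex-5-enoate, via α-silyloxy ketone 7 (not isolated)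
Conditions: mCPBA (1.05 equiv), CH2Cl2, −20 °C; then 1 M HCl, THF, 0 °C
Reagents that add atoms: mCPBA, OOC(=O)c1cccc(Cl)c1
Why: Rubottom oxidation: the electron-rich tetrasubstituted enol ether is epoxidised far faster than the terminal vinyl group, the peracid should approach anti to the homoallylic acyloxy group (as in peracid epoxidations of 3-acyloxy-β-ionone-type rings), and epoxide opening with 1,4-silyl shift gives 7, whose mild hydrolysis frees ketol 8 with the new C–O bond trans to the ester (3R).

Step 6
Reactants: 8 (1S,3R)-3-hydroxy-3,5,5-trimethyl-4-oxocyclohexyl hex-5-enoate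
Product: 10 (−)-loliolide hex-5-enoate [(6S,7aR)-4,4,7a-trimethyl-2-oxo-2,4,5,6,7,7a-hexahydro-1-benzofuran-6-yl hex-5-enoate], via ester ylide 9 (not isolated)
Conditions: Ph3P=C=C=O (1.5 equiv), toluene, reflux
Reagents that add atoms: ketenylidenetriphenylphosphorane (Bestmann ylide), O=C=C=P(c1ccccc1)(c1ccccc1)c1ccccc1
Why: Butenolide synthesis from an α-hydroxy ketone with the Bestmann ylide: the tertiary OH adds across the cumulene to give stabilised ylide 9, whose intramolecular Wittig reaction with the neighbouring ketone closes the five-membered ring under neutral conditions that spare the ester and the vinyl group, and the C7a–O bond is never broken, so its configuration is kept.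

Step 7
Reactants: 10 (−)-loliolide hex-5-enoate; 11 1-bromodecane
Product: 13 (−)-3-O-palmitoylloliolide, via B-alkyl-9-BBN 12 (not isolated)
Conditions: 9-BBN, THF, rt; then 11, Pd(OAc)2 (cat.), PCy3 (cat.), K3PO4·H2O, THF, rt
Reagents that add atoms: none
Why: 9-BBN adds to the only unhindered alkene, the terminal C5'=C6' vinyl group, in the anti-Markovnikov sense and puts boron on C6' (12); hydroxide from K3PO4·H2O turns 12 into its borate, Pd(0)/PCy3 inserts into the C–Br bond of 11 by an SN2-type oxidative addition, the primary alkyl group moves from boron to palladium, and reductive elimination forms C6'–C7'. The closest known reaction type is the Suzuki–Miyaura alkyl–alkyl cross-coupling of B-alkyl-9-BBN reagents with unactivated primary alkyl bromides that carry β-hydrogens, run at room temperature with a bulky electron-rich trialkylphosphine that makes coupling faster than β-hydride elimination. No ring is closed and no stereocentre is created; C6 and C7a carry no acidic hydrogen and lie far from the reacting carbons, so both should pass through unchanged. Chemoselectivity is needed three times: in the hydroboration the butenolide C3=C3a bond is trisubstituted, conjugated and walled in by the quaternary C4 and C7a, and esters are inert to 9-BBN at room temperature; in the palladium cycle the allylic C7a–O1 bond lies in the plane of the lactone ring, orthogonal to the C3=C3a π-orbitals, so π-allyl ionisation has no orbital overlap; and the mild phosphate base at room temperature should leave the C6 ester and the lactone intact. The vinyl group is the only helper of the route and is used up in the same flask, so nothing has to be removed after the coupling.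

**Compound list**

1 | ketoisophorone (2,6,6-trimethylcyclohex-2-ene-1,4-dione) | CC1=CC(=O)CC(C)(C)C1=O | starting material
2 | (6R)-levodione | C[C@@H]1CC(=O)CC(C)(C)C1=O | intermediate
3 | (4R,6R)-actinol | C[C@@H]1C[C@@H](O)CC(C)(C)C1=O | intermediate
4 | hex-5-enoyl chloride | C=CCCCC(=O)Cl | starting material
5 | (1R,5R)-3,3,5-trimethyl-4-oxocyclohexyl hex-5-enoate | C[C@@H]1C[C@@H](OC(=O)CCCC=C)CC(C)(C)C1=O | intermediate
6 | (1R)-3,5,5-trimethyl-4-(trimethylsilyloxy)cyclohex-3-en-1-yl hex-5-enoate | CC1=C(O[Si](C)(C)C)C(C)(C)C[C@H](OC(=O)CCCC=C)C1 | intermediate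
7 | (1S,3R)-3,5,5-trimethyl-4-oxo-3-(trimethylsilyloxy)cyclohexyl hex-5-enoate (α-silyloxy ketone, not isolated) | C[C@@]1(O[Si](C)(C)C)C[C@@H](OC(=O)CCCC=C)CC(C)(C)C1=O | intermediate
8 | (1S,3R)-3-hydroxy-3,5,5-trimethyl-4-oxocyclohexyl hex-5-enoate (3-OH trans to the 1-acyloxy group) | C[C@@]1(O)C[C@@H](OC(=O)CCCC=C)CC(C)(C)C1=O | intermediate
9 | (triphenylphosphoranylidene)acetate of ketol 8 (ester ylide, not isolated) | C[C@@]1(OC(=O)C=P(c2ccccc2)(c2ccccc2)c2ccccc2)C[C@@H](OC(=O)CCCC=C)CC(C)(C)C1=O | intermediate
10 | (−)-loliolide hex-5-enoate | C=CCCCC(=O)O[C@H]1CC(C)(C)C2=CC(=O)O[C@]2(C)C1 | intermediate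
11 | 1-bromodecane | CCCCCCCCCCBr | starting material
12 | (−)-loliolide 6-(9-borabicyclo[3.3.1]nonan-9-yl)hexanoate (B-alkyl-9-BBN, not isolated) | O=C(CCCCCB1C2CCCC1CCC2)O[C@H]1CC(C)(C)C2=CC(=O)O[C@]2(C)C1 | intermediate
13 | (−)-3-O-palmitoylloliolide [(6S,7aR)-4,4,7a-trimethyl-2-oxo-2,4,5,6,7,7a-hexahydro-1-benzofuran-6-yl hexadecanoate] | CCCCCCCCCCCCCCCC(=O)O[C@H]1CC(C)(C)C2=CC(=O)O[C@]2(C)C1 | target

Total step count: 7
Longest linear sequence: 7 steps (1 to 13)

**Steps most likely to fail**

**Step 5.** Facial selectivity of the peracid attack may be poor. The directing acyloxy group is only homoallylic, and the pseudo-axial methyl of the CMe2 group hinders the face that is wanted.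

The fallback sets out from 5 and comes back at 10. It lets the carboxyl group of the future lactone make the C7a–O bond instead of an external oxidant.
- Ketone 5 is converted with Tf2O and 2,6-di-tert-butyl-4-methylpyridine in CH2Cl2 into the enol triflate F1.
- Negishi-type coupling with tert-butyl (bromozincio)acetate, the Reformatsky reagent, under Pd(0) gives the β,γ-unsaturated tert-butyl ester F2.
- TFA liberates the free acid F3.
- Iodolactonisation under equilibrating conditions (I2, MeCN) gives the iodolactone F4.
- DBU removes HI to give 10.

Iodonium formation is reversible. Ring closure follows the Fürst–Plattner rule through the chair-like transition state that keeps the acyloxy group equatorial. This places the lactone oxygen axial at C7a on the face opposite the ester. That isomer is also the less strained one, so kinetic and thermodynamic control point the same way.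

**Step 6.** Addition of the hindered tertiary alcohol to the cumulene may be slow. The stabilised ylide may also fail to attack a ketone that lies between two quaternary carbons, and the material may decompose on long heating.

The fallback sets out from 8 and comes back at 10. It replaces the olefination by an aldol-type C–C bond formation followed by elimination.
- Bromoacetyl bromide and pyridine give the bromoacetate F5.
- SmI2 (2 equiv, THF, −78 °C) reduces the C–Br bond first. It then triggers an intramolecular Reformatsky addition to the ketone, which gives the cis-fused 3a-hydroxy lactone F6.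
- SOCl2 in pyridine dehydrates F6. Only the C3 hydrogens are available because C4 and C7a are quaternary, so 10 is the only possible alkene.

**Step 7.** β-Hydride elimination from the decylpalladium species, protodeboronation of 12 or slow transmetalation may consume both partners without coupling.

The fallback sets out from 12 (made from 10 as in step 7) and from 11, and comes back at 13. It forms the same C6'–C7' bond with the polarity of the two halves reversed and without base.
- Borane 12 is oxidised in the flask with NaBO3·4H2O to the 6-hydroxyhexanoate F7.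
- An Appel reaction (I2, PPh3, imidazole) gives the 6-iodohexanoate F8.
- Bromide 11 is converted with zinc dust (cat. I2, DMA) into decylzinc bromide F9.
- A Negishi alkyl–alkyl coupling of F8 with F9 (Pd2(dba)3, tricyclopentylphosphine, N-methylimidazole, THF/NMP, 80 °C) gives 13.

**Further compounds**

F1 | step 5 | enol triflate, (1R)-3,5,5-trimethyl-4-(trifluoromethylsulfonyloxy)cyclohex-3-en-1-yl hex-5-enoate | CC1=C(OS(=O)(=O)C(F)(F)F)C(C)(C)C[C@H](OC(=O)CCCC=C)C1
F2 | step 5 | β,γ-unsaturated tert-butyl ester, tert-butyl 2-[(4R)-4-(hex-5-enoyloxy)-2,6,6-trimethylcyclohex-1-en-1-yl]acetate | CC1=C(CC(=O)OC(C)(C)C)C(C)(C)C[C@H](OC(=O)CCCC=C)C1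
F3 | step 5 | free acid, 2-[(4R)-4-(hex-5-enoyloxy)-2,6,6-trimethylcyclohex-1-en-1-yl]acetic acid | CC1=C(CC(=O)O)C(C)(C)C[C@H](OC(=O)CCCC=C)C1
F4 | step 5 | iodolactone, (3aR,6S,7aR)-3a-iodo-4,4,7a-trimethyl-2-oxooctahydro-1-benzofuran-6-yl hex-5-enoate | C=CCCCC(=O)O[C@H]1CC(C)(C)[C@]2(I)CC(=O)O[C@]2(C)C1
F5 | step 6 | bromoacetate, (1S,3R)-3-(2-bromoacetoxy)-3,5,5-trimethyl-4-oxocyclohexyl hex-5-enoate | C[C@@]1(OC(=O)CBr)C[C@@H](OC(=O)CCCC=C)CC(C)(C)C1=O
F6 | step 6 | cis-fused 3a-hydroxy lactone, (3aR,6S,7aR)-3a-hydroxy-4,4,7a-trimethyl-2-oxooctahydro-1-benzofuran-6-yl hex-5-enoate | C=CCCCC(=O)O[C@H]1CC(C)(C)[C@]2(O)CC(=O)O[C@]2(C)C1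
F7 | step 7 | 6-hydroxyhexanoate of (−)-loliolide | OCCCCCC(=O)O[C@H]1CC(C)(C)C2=CC(=O)O[C@]2(C)C1
F8 | step 7 | 6-iodohexanoate of (−)-loliolide | ICCCCCC(=O)O[C@H]1CC(C)(C)C2=CC(=O)O[C@]2(C)C1
F9 | step 7 | decylzinc bromide | CCCCCCCCCC[Zn]Br
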